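**Retrosynthetic overview**
1. The C7 hydroxyl is added last by enolate oxidation; the C3 ester comes from the 3β-alcohol and (2E,4E,6R)-6-hydroxy-6-methylocta-2,4-dienoic acid, itself made from (S)-2-methylglycidol.
2. The 3β-alcohol comes from the bicyclic 1,9-dien-8-one by ε-C–H oxidation to the 3,8-dione and face-selective reduction of the C3 ketone.
3. Key disconnection: the C5–C10 bond. Rings A and B form together from an achiral ten-membered trienone by a proton-triggered transannular cyclisation, 1,2-hydride shift and 1,2-methyl shift (germacrene A → eudesmyl → eremophilenyl logic) under a chiral confined acid.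
4. The ten-membered ring comes from a purchased cyclohexenone by anionic acetylenic oxy-Cope ring expansion, then methyl addition with Stork–Danheiser transposition.
5. Ring order: six-membered ring (bought) → ten-membered ring → rings A and B in one step.

Assumption: locants C1–C10 follow eremophilane numbering (C3 ester, C4 and C5 methyls, C7 hydroxyl, C8 ketone, C9=C10 and C1=C2 alkenes); β is the face that carries the two methyl groups.
Assumption: the sense of induction of the chiral acid in step 5 cannot be predicted and must be found by experiment; the antipode that gives (4aR,5S)-10 is used.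

**Route**

Step 1
Reactants: 1 3-ethoxycyclohex-2-en-1-one; 2 2-bromopropene
Product: 3 3-ethoxy-6-(prop-1-en-2-yl)cyclohex-2-en-1-one
Conditions: LiN(SiMe3)2 (2.1 equiv), Pd(OAc)2 (3 mol %), P(t-Bu)3·HBF4 (6 mol %), THF/toluene, 0 → 25 °C; AcOH quench at −78 °C
Reagents that add atoms: none
Why: Palladium-catalysed α-alkenylation of a ketone enolate (Buchwald–Hartwig-type enolate coupling): the kinetic C6 enolate of the vinylogous ester couples with the 2-propenyl palladium bromide, the more acidic product stays as its dienolate until the cold acid quench protonates the α-carbon so the isopropenyl group stays out of conjugation, and the racemic C6 centre is erased in step 3.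

Step 2
Reactants: 3 3-ethoxy-6-(prop-1-en-2-yl)cyclohex-2-en-1-one
Product: 4 3-ethoxy-1-ethynyl-6-(prop-1-en-2-yl)cyclohex-2-en-1-ol
Conditions: HC≡CMgBr (2 equiv), CeCl3 (2 equiv), THF, −78 → −20 °C; sat. NaHCO3 work-up, used crude
Reagents that add atoms: ethynylmagnesium bromide (C#C[Mg]Br)
Why: 1,2-Addition of a weakly basic cerium-modified acetylide (Imamoto conditions) to the vinylogous-ester carbonyl outruns enolisation of the doubly activated C6–H; both carbinol epimers form and both are used because this centre becomes the ketone carbon in step 3.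

Step 3
Reactants: 4 3-ethoxy-1-ethynyl-6-(prop-1-en-2-yl)cyclohex-2-en-1-ol
Product: 6 (2E,6E,9Z)-3-ethoxy-7-methylcyclodeca-2,6,9-trien-1-one, via potassium allenolate 5 (not isolated)
Conditions: KH (1.05 equiv), 18-crown-6, THF, 0 → 25 °C; sat. NH4Cl
Reagents that add atoms: none
Why: Anionic acetylenic oxy-Cope rearrangement ([3,3] ring expansion by four atoms): the potassium alkoxide of the 1,5-enyne rearranges through a chair-like array with the ring C–C bond pseudo-equatorial, which gives the (6E) trisubstituted alkene from either epimer, the allenolate is protonated at its central carbon from the exo side to give the (9Z) enone, and one equivalent of base leaves the alkyne C–H alone; no stereocentre remains.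

Step 4
Reactants: 6 (2E,6E,9Z)-3-ethoxy-7-methylcyclodeca-2,6,9-trien-1-one
Product: 8 (2E,4Z,7E)-3,7-dimethylcyclodeca-2,4,7-trien-1-one, via tertiary carbinol 7 (not isolated)
Conditions: MeLi, CeCl3, THF, −78 °C; sat. NH4Cl; then oxalic acid (10 mol %), THF/H2O, 0 °C
Reagents that add atoms: methyllithium (C[Li]); water (O)
Why: Stork–Danheiser sequence: methylcerium adds 1,2 to the cross-conjugated ketone, and mild aqueous acid hydrolyses the enol ether and eliminates the tertiary hydroxyl so the carbonyl moves to the former C–OEt carbon, water trapping the alkoxy-allyl cation faster than it can cyclise; the product is achiral.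

Step 5
Reactants: 8 (2E,4Z,7E)-3,7-dimethylcyclodeca-2,4,7-trien-1-one
Product: 10 (4aR,5S)-4a,5-dimethyl-4,4a,5,6-tetrahydronaphthalen-2(3H)-one, via eudesmyl cation 9 (not isolated)
Conditions: the appropriate enantiomer of the IDPi acid, O,O′-bis[3,3′-di(2-naphthyl)-1,1′-binaphthalene-2,2′-diyl] N,N′-bis(trifluoromethylsulfonyl)imidodiphosphorimidate (5 mol %), toluene, −40 → −20 °C
Reagents that add atoms: none
Why: Proposed new method: O-protonation of the dienone by the confined chiral acid gives a hydroxypentadienyl cation paired with the chiral anion; C5 of the (E)-trisubstituted alkene attacks C10 across the ring (neryl-to-terpinyl-type closure through a chair-like transition state), forming the C5–C10 bond and both six-membered rings as the trans-fused tertiary C4 cation 9; the axial 5α-H then shifts suprafacially to C4 (setting the 4β-methyl) and the axial 10β-methyl shifts to C5 (setting the quaternary 5β-methyl cis to it), which leaves the charge at C10 as the O-protonated linear dienone, the thermodynamic sink that releases the proton for turnover; the face is chosen in the C–C bond-forming step inside the chiral ion pair and relayed by the two stereospecific shifts, early alkene-forming proton loss is reversible under the strong acid, and any (2Z) isomer of 8 equilibrates through the same cation; the closest known reactions are the acid-induced transannular cyclisation of germacrone-type cyclodecadienones to eudesmanes, Westphalen-type 1,2-methyl shifts (eudesmane → eremophilane) and asymmetric Nazarov and polyene cyclisations catalysed by imidodiphosphorimidate acids.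

Step 6
Reactants: 10 (4aR,5S)-4a,5-dimethyl-4,4a,5,6-tetrahydronaphthalen-2(3H)-one
Product: 11 (4aR,5R)-4a,5-dimethyl-4,4a-dihydronaphthalene-2,6(3H,5H)-dione
Conditions: t-BuOOH (5 equiv), Pd(OH)2/C (5 mol %), K2CO3 (0.25 equiv), CH2Cl2, 4 °C
Reagents that add atoms: tert-butyl hydroperoxide (CC(C)(C)OO)
Why: Corey–Yu-type allylic C–H oxidation (peroxy-radical chain, then collapse of the allylic peroxide to the ketone): the C3 methylene is the only doubly activated C–H (allylic and ε to the dienone, as in β-ionone → 4-oxo-β-ionone), the near-neutral heterogeneous medium leaves the now enolisable C4 centre alone, and no stereocentre is formed.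

Step 7
Reactants: 11 (4aR,5R)-4a,5-dimethyl-4,4a-dihydronaphthalene-2,6(3H,5H)-dione
Product: 13 (4aR,5R,6S)-6-hydroxy-4a,5-dimethyl-4,4a,5,6-tetrahydronaphthalen-2(3H)-one, via lithium enolate 12 (not isolated)
Conditions: LiN(SiMe3)2 (1.05 equiv), THF, −78 °C; then i-Bu2AlH (1.2 equiv), −78 °C; Rochelle salt work-up
Reagents that add atoms: none
Why: Barton-type protection of a ketone as its enolate followed by 1,2-reduction: the base removes a C7 methylene proton (the C4–H beside the quaternary carbon is much slower), the C8 enolate is inert to hydride, and i-Bu2AlH attacks the C3 carbonyl from the α face, opposite the axial C5 methyl and the C4 methyl, which places the new hydroxyl β (3S in the target).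

Step 8
Reactants: 14 [(2S)-2-methyloxiran-2-yl]methanol
Product: 15 (2R)-2-methylbutane-1,2-diol
Conditions: MeMgBr (3 equiv), CuI (10 mol %), THF, −30 → 0 °C; sat. NH4Cl
Reagents that add atoms: methylmagnesium bromide (C[Mg]Br)
Why: Copper-catalysed Grignard opening of a 2,2-disubstituted epoxide at its CH2 carbon (SN2); the tertiary stereocentre is not touched and the descriptor changes from S to R only because the CIP ranks change.

Step 9
Reactants: 15 (2R)-2-methylbutane-1,2-diol; 16 ethyl (2E)-4-(diethoxyphosphoryl)but-2-enoate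
Product: 18 ethyl (2E,4E,6R)-6-hydroxy-6-methylocta-2,4-dienoate, via hydroxy aldehyde 17 (not isolated)
Conditions: (COCl)2, DMSO, CH2Cl2, −78 °C; Et3N; then lithium salt of 16 (3 equiv, from LiN(SiMe3)2, THF), −78 → 0 °C
Reagents that add atoms: none
Why: Swern oxidation of the primary hydroxyl (the tertiary one cannot be oxidised) and direct vinylogous Horner–Wadsworth–Emmons olefination of the labile α-hydroxy aldehyde with the γ-anion of the phosphonocrotonate, which forms the new C4=C5 bond E and keeps C2=C3 E; the carbinol centre is untouched.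

Step 10
Reactants: 18 ethyl (2E,4E,6R)-6-hydroxy-6-methylocta-2,4-dienoate
Product: 19 (2E,4E,6R)-6-hydroxy-6-methylocta-2,4-dienoic acid
Conditions: LiOH, THF/H2O, 25 °C; then 1 M HCl to pH 3 at 0 °C
Reagents that add atoms: lithium hydroxide ([Li+].[OH-])
Why: Ester saponification; the tertiary dienylic alcohol survives base and brief cold acidification because its ionisation would give a cation conjugated with the carboxyl group.

Step 11
Reactants: 13 (4aR,5R,6S)-6-hydroxy-4a,5-dimethyl-4,4a,5,6-tetrahydronaphthalen-2(3H)-one; 19 (2E,4E,6R)-6-hydroxy-6-methylocta-2,4-dienoic acid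
Product: 20 (1R,2S,8aR)-1,8a-dimethyl-6-oxo-1,2,6,7,8,8a-hexahydronaphthalen-2-yl (2E,4E,6R)-6-hydroxy-6-methylocta-2,4-dienoate
Conditions: 2-methyl-6-nitrobenzoic anhydride (1.3 equiv), Et3N, 4-(dimethylamino)pyridine (0.3 equiv), CH2Cl2, 25 °C
Reagents that add atoms: none
Why: Shiina esterification (mixed anhydride, then acyl transfer by 4-(dimethylamino)pyridine) acylates the hindered 3β-hydroxyl with retention at C3; the tertiary hydroxyl of the acid is too hindered to compete and the acid has no γ-hydrogen through which the diene could deconjugate.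

Step 12
Reactants: 20 (1R,2S,8aR)-1,8a-dimethyl-6-oxo-1,2,6,7,8,8a-hexahydronaphthalen-2-yl (2E,4E,6R)-6-hydroxy-6-methylocta-2,4-dienoate
Product: 22 (1R,2S,7R,8aR)-7-hydroxy-1,8a-dimethyl-6-oxo-1,2,6,7,8,8a-hexahydronaphthalen-2-yl (2E,4E,6R)-6-hydroxy-6-methylocta-2,4-dienoate, via dipotassium enolate 21 (not isolated)
Conditions: KN(SiMe3)2 (2.3 equiv), THF, −78 °C; then 2-(phenylsulfonyl)-3-phenyloxaziridine, −78 °C; sat. NH4Cl
Reagents that add atoms: 2-(phenylsulfonyl)-3-phenyloxaziridine (O=S(=O)(c1ccccc1)N1OC1c1ccccc1)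
Why: Davis α-hydroxylation of a kinetic enolate: the first equivalent of base makes the tertiary alkoxide, the second removes a C7 proton to give the cross-conjugated enolate, and the oxaziridine delivers oxygen to C7 from the α face, anti to the axial C5 methyl that shields the β face, giving the equatorial 7α-hydroxyl (7R).

**Compound list**
1 | 3-ethoxycyclohex-2-en-1-one | CCOC1=CC(=O)CCC1 | starting material
2 | 2-bromopropene | CC(Br)=C | starting material
3 | (±)-3-ethoxy-6-(prop-1-en-2-yl)cyclohex-2-en-1-one | CCOC1=CC(=O)C(CC1)C(C)=C | intermediate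
4 | 3-ethoxy-1-ethynyl-6-(prop-1-en-2-yl)cyclohex-2-en-1-ol (racemic; both C1 epimers) | CCOC1=CC(O)(C#C)C(CC1)C(C)=C | intermediate
5 | potassium (5E,9E)-9-ethoxy-5-methylcyclodeca-1,2,5,9-tetraen-1-olate (allenolate) | [K+].[O-]C1=C=CC/C(C)=C/CC/C(OCC)=C\1 | intermediate
6 | (2E,6E,9Z)-3-ethoxy-7-methylcyclodeca-2,6,9-trien-1-one | O=C1/C=C(OCC)\CC/C=C(C)/C/C=C\1 | intermediate
7 | (2E,6E,9Z)-3-ethoxy-1,7-dimethylcyclodeca-2,6,9-trien-1-ol (racemic) | OC1(C)/C=C(OCC)\CC/C=C(C)/C/C=C\1 | intermediate
8 | (2E,4Z,7E)-3,7-dimethylcyclodeca-2,4,7-trien-1-one | O=C1/C=C(C)/C=C\C/C(C)=C/CC1 | intermediate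
9 | trans-fused eudesmyl-type cation (C5–C10 bond formed, 10β-methyl, 5α-H, charge at C4, C8 as enol) | OC1=C[C@@]2(C)C=CC[C+](C)[C@@H]2CC1 | intermediate
10 | (4aR,5S)-4a,5-dimethyl-4,4a,5,6-tetrahydronaphthalen-2(3H)-one | O=C1CC[C@]2(C)[C@@H](C)CC=CC2=C1 | intermediate
11 | (4aR,5R)-4a,5-dimethyl-4,4a-dihydronaphthalene-2,6(3H,5H)-dione | O=C1CC[C@]2(C)[C@@H](C)C(=O)C=CC2=C1 | intermediate
12 | lithium C7–C8 enolate of 11 | [Li+].[O-]C1=CC[C@]2(C)[C@@H](C)C(=O)C=CC2=C1 | intermediate
13 | (4aR,5R,6S)-6-hydroxy-4a,5-dimethyl-4,4a,5,6-tetrahydronaphthalen-2(3H)-one | O=C1CC[C@]2(C)[C@@H](C)[C@@H](O)C=CC2=C1 | intermediate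
14 | [(2S)-2-methyloxiran-2-yl]methanol ((S)-2-methylglycidol) | C[C@]1(CO)CO1 | starting material
15 | (2R)-2-methylbutane-1,2-diol | CC[C@@](C)(O)CO | intermediate
16 | ethyl (2E)-4-(diethoxyphosphoryl)but-2-enoate | CCOC(=O)/C=C/CP(=O)(OCC)OCC | starting material
17 | (2R)-2-hydroxy-2-methylbutanal | CC[C@@](C)(O)C=O | intermediate
18 | ethyl (2E,4E,6R)-6-hydroxy-6-methylocta-2,4-dienoate | CC[C@@](C)(O)/C=C/C=C/C(=O)OCC | intermediate
19 | (2E,4E,6R)-6-hydroxy-6-methylocta-2,4-dienoic acid | CC[C@@](C)(O)/C=C/C=C/C(=O)O | intermediate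
20 | (1R,2S,8aR)-1,8a-dimethyl-6-oxo-1,2,6,7,8,8a-hexahydronaphthalen-2-yl (2E,4E,6R)-6-hydroxy-6-methylocta-2,4-dienoate | CC[C@@](C)(O)/C=C/C=C/C(=O)O[C@H]1C=CC2=CC(=O)CC[C@]2(C)[C@H]1C | intermediate
21 | dipotassium salt of 20 (tertiary alkoxide and C7–C8 enolate) | [K+].[K+].CC[C@@](C)([O-])/C=C/C=C/C(=O)O[C@H]1C=CC2=CC([O-])=CC[C@]2(C)[C@H]1C | intermediate
22 | (1R,2S,7R,8aR)-7-hydroxy-1,8a-dimethyl-6-oxo-1,2,6,7,8,8a-hexahydronaphthalen-2-yl (2E,4E,6R)-6-hydroxy-6-methylocta-2,4-dienoate (CNP0260852.1) | CC[C@@](C)(O)/C=C/C=C/C(=O)O[C@H]1C=CC2=CC(=O)[C@H](O)C[C@]2(C)[C@H]1C | target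

**Step count**
Total: 12 steps. Longest linear sequence: 9 steps (steps 1–7, 11, 12); the acid 19 is made in 3 steps (8–10).

**Three steps most likely to fail**

Step 5 (the cascade may stop at eudesmane alkenes, close cis, or give low enantiomeric excess). The fallback sets out from 8 and comes back at 13. Compound 8 is treated with catalytic CF3SO3H in 1,1,1,3,3,3-hexafluoropropan-2-ol/CH2Cl2 at −40 °C, a stronger non-basic medium in which every deprotonated by-product re-enters the cation manifold. This gives racemic material, that is 10 together with the mirror-image dienone F1. The racemate is taken through steps 6 and 7, where the mirror-image dione F2 and the mirror-image alcohol F3 accompany 11 and 13. The racemic alcohol is esterified with (S)-2-methoxy-2-phenylacetic acid (2-methyl-6-nitrobenzoic anhydride, 4-(dimethylamino)pyridine) to give the diastereomeric mandelate of 13 F4 and the mandelate of the mirror-image alcohol F5. These are separated on silica, and F4 is cleaved with K2CO3 in methanol to return 13.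

Step 3 (retro-ethynylation, wrong alkene geometry or strain in the triply unsaturated ring). The fallback sets out from 3 and comes back at 10. Vinylmagnesium bromide/CeCl3 is added instead of the acetylide to give the vinyl carbinol F6. The classical anionic oxy-Cope rearrangement (KH, 18-crown-6) then gives the ten-membered dienone vinylogous ester F7. MeLi/CeCl3 followed by aqueous oxalic acid, through the methyl carbinol F8 (not isolated), gives the macrocyclic dienone F9. The same chiral-acid cascade (with whichever acid enantiomer leads to the 4aR,5S series), now from a simpler hydroxyallyl cation, gives the bicyclic enone F10. Chloranil in refluxing t-BuOH then dehydrogenates C1–C2 to give 10.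

Step 7 (incomplete or unselective enolisation would let hydride reach the C8 ketone). The fallback sets out from 11 and comes back at 13. The C8 ketone is masked covalently with t-BuMe2SiOSO2CF3/Et3N as the silyl dienol ether F11. i-Bu2AlH then reduces the C3 ketone from the α face to the silyl dienol ether alcohol F12. Bu4NF buffered with AcOH releases the C8 ketone and gives 13.

**Further compounds**
F1 | step 5 | (4aS,5R)-4a,5-dimethyl-4,4a,5,6-tetrahydronaphthalen-2(3H)-one | O=C1CC[C@@]2(C)[C@H](C)CC=CC2=C1
F2 | step 5 | (4aS,5S)-4a,5-dimethyl-4,4a-dihydronaphthalene-2,6(3H,5H)-dione | O=C1CC[C@@]2(C)[C@H](C)C(=O)C=CC2=C1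
F3 | step 5 | (4aS,5S,6R)-6-hydroxy-4a,5-dimethyl-4,4a,5,6-tetrahydronaphthalen-2(3H)-one | O=C1CC[C@@]2(C)[C@H](C)[C@H](O)C=CC2=C1
F4 | step 5 | (1R,2S,8aR)-1,8a-dimethyl-6-oxo-1,2,6,7,8,8a-hexahydronaphthalen-2-yl (2S)-2-methoxy-2-phenylacetate | O=C1CC[C@]2(C)[C@@H](C)[C@@H](OC(=O)[C@@H](OC)c3ccccc3)C=CC2=C1
F5 | step 5 | (1S,2R,8aS)-1,8a-dimethyl-6-oxo-1,2,6,7,8,8a-hexahydronaphthalen-2-yl (2S)-2-methoxy-2-phenylacetate | O=C1CC[C@@]2(C)[C@H](C)[C@H](OC(=O)[C@@H](OC)c3ccccc3)C=CC2=C1
F6 | step 3 | 1-ethenyl-3-ethoxy-6-(prop-1-en-2-yl)cyclohex-2-en-1-ol (racemic; both C1 epimers) | CCOC1=CC(O)(C=C)C(CC1)C(C)=C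
F7 | step 3 | (2E,6E)-3-ethoxy-7-methylcyclodeca-2,6-dien-1-one | O=C1/C=C(OCC)\CC/C=C(C)/CCC1
F8 | step 3 | (2E,6E)-3-ethoxy-1,7-dimethylcyclodeca-2,6-dien-1-ol (racemic) | OC1(C)/C=C(OCC)\CC/C=C(C)/CCC1
F9 | step 3 | (2E,7E)-3,7-dimethylcyclodeca-2,7-dien-1-one | O=C1/C=C(C)/CCC/C(C)=C/CC1
F10 | step 3 | (4aR,5S)-4a,5-dimethyl-4,4a,5,6,7,8-hexahydronaphthalen-2(3H)-one | O=C1CC[C@]2(C)[C@@H](C)CCCC2=C1
F11 | step 7 | C8 tert-butyldimethylsilyl dienol ether of 11, (4aR,5R)-2-[(tert-butyldimethylsilyl)oxy]-4a,5-dimethyl-4a,5-dihydronaphthalen-6(4H)-one | CC(C)(C)[Si](C)(C)OC1=CC[C@]2(C)[C@@H](C)C(=O)C=CC2=C1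
F12 | step 7 | C8 tert-butyldimethylsilyl dienol ether of 13, (1R,2S,8aR)-6-[(tert-butyldimethylsilyl)oxy]-1,8a-dimethyl-1,2,8,8a-tetrahydronaphthalen-2-ol | CC(C)(C)[Si](C)(C)OC1=CC[C@]2(C)[C@@H](C)[C@@H](O)C=CC2=C1
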